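**Retrosynthetic overview**

- Locants used below (cadinane numbering): C1 ring-fusion CH, C4 spiro carbon, C5=C6 alkene, C7 (isopropyl), C10 (methyl), C15 pyran CH2, C1' benzylic carbon.
- The dihydropyran ring is closed last by an oxa-Diels–Alder reaction of the ortho-quinone methide (2,4,6-trihydroxyisophthalaldehyde + benzaldehyde) with the exocyclic C4=C15 bond of the (1S,4R,4aR)-4(15),5-diene; this sets C4 and C1'.
- The diene comes from the C5=C6 enone by methylenation, and the enone from a cis-fused decalone by Saegusa–Ito oxidation.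
- The decalone comes from a methylidene-pinane: radical cyclobutane opening and hydrogenation unveil the C7 isopropyl and set the C10 methyl. Its ring A is made by a Diels–Alder reaction of (+)-apoverbenone, anti to the gem-dimethyl bridge; this sets C1 cis to the C10 methyl, which a Robinson annulation of menthone would not (it gives the C1 epimer).
- Ring order: ring B (bought, the six-membered ring of (+)-nopinone, which carries the C7 stereocentre), then ring A, then cyclobutane opening, then the dihydropyran ring.

Assumption: (1R,5S)-(+)-nopinone, 2-(tert-butyldimethylsilyloxy)buta-1,3-diene and 2,4,6-trihydroxybenzene-1,3-dicarbaldehyde are taken as purchasable.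

**Route**

Step 1
Reactants: 1 (1R,5S)-6,6-dimethylbicyclo[3.1.1]heptan-2-one [(+)-nopinone]
Product: 2 (1R,5R)-6,6-dimethylbicyclo[3.1.1]hept-3-en-2-one [(+)-apoverbenone]
Conditions: IBX (2 equiv), DMSO/PhF, 70 °C
Reagents that add atoms: none
Why: IBX dehydrogenation of a ketone to its enone (Nicolaou oxidation) can only desaturate C3–C4 because the other alpha carbon is a bridgehead, and both stereocentres are bridgeheads that are not touched.

Step 2
Reactants: 2 (+)-apoverbenone; 3 2-(tert-butyldimethylsilyloxy)buta-1,3-diene
Product: 4 (1R,2S,7S,9R)-4-(tert-butyldimethylsilyloxy)-10,10-dimethyltricyclo[7.1.1.0(2,7)]undec-4-en-8-one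
Conditions: PhMe, 150 °C, sealed tube, BHT (cat.)
Reagents that add atoms: none
Why: In this thermal normal-demand Diels–Alder reaction the diene adds to the strained enone on the face away from the gem-dimethyl bridge (whose inner methyl covers the other face), so the two new C–C bonds are cis to each other and trans to the bridge carbon that becomes the C7 isopropyl, which sets C1 (and a temporary C6 centre), while the 2-silyloxy group directs the para regiochemistry that places the masked ketone on the future C4.

Step 3
Reactants: 4 Diels–Alder adduct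
Product: 6 (1R,2S,7S,9R)-10,10-dimethyl-8-methylidenetricyclo[7.1.1.0(2,7)]undecan-4-one, via methylidene silyl enol ether 5 (not isolated)
Conditions: Ph3PCH3Br, KOtBu, THF, 0 → 65 °C; then TBAF, AcOH, THF, 0 °C
Reagents that add atoms: methyltriphenylphosphonium bromide (used as its ylide), C[P+](c1ccccc1)(c1ccccc1)c1ccccc1.[Br-]
Why: Wittig methylenation of the bicyclic ketone followed by fluoride cleavage of the silyl enol ether creates no stereocentre, and the alpha stereocentre C1 is safe toward the basic ylide because its substituent already sits in the favoured position anti to the gem-dimethyl bridge.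

Step 4
Reactants: 6 tricyclic methylidene ketone
Product: 7 (4aR,5R,8S,8aS)-5-methyl-8-(propan-2-yl)octahydronaphthalen-2(1H)-one (cis-fused)
Conditions: Mn(dpm)3 (10 mol %), PhSiH3, t-BuOOH, i-PrOH, 22 °C
Reagents that add atoms: none
Why: In this Mukaiyama-type metal-hydride hydrogen-atom-transfer hydrogenation, H-atom transfer to the exocyclic methylidene gives a tertiary cyclobutylcarbinyl radical that fragments with strain release to the ring B trisubstituted alkene and a tertiary radical (reduced to the C7 isopropyl), and the same conditions then hydrogenate that alkene under thermodynamic control, the C10 radical taking hydrogen on the face away from the axial C1–C2 bond so that the new methyl is equatorial and cis to C2 (10R).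

Step 5
Reactants: 7 cis-fused decalone
Product: 9 (4aR,5R,8S)-5-methyl-8-(propan-2-yl)-4,4a,5,6,7,8-hexahydronaphthalen-2(3H)-one, via trimethylsilyl enol ether 8 (not isolated)
Conditions: TMSOTf, Et3N, CH2Cl2, 0 °C → rt; then Pd(OAc)2 (1.1 equiv), MeCN, rt
Reagents that add atoms: none
Why: In this Saegusa–Ito oxidation the cis-fused ketone enolises under equilibrating silylation toward the ring-fusion side (C4=C5) and palladium-mediated dehydrosilylation gives the C5=C6 enone, which removes only the temporary C6 stereocentre while C1 (not alpha to the ketone), C7 and C10 are untouched.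

Step 6
Reactants: 9 enone
Product: 10 (1S,4R,4aR)-4-methyl-7-methylidene-1-(propan-2-yl)-1,2,3,4,4a,5,6,7-octahydronaphthalene
Conditions: Cp2TiMe2, PhMe, 65 °C, dark
Reagents that add atoms: dimethyltitanocene (Cp2TiMe2), C[Ti](C)(C1C=CC=C1)C1C=CC=C1
Why: Petasis methylenation turns the enone carbonyl into the exocyclic C4=C15 alkene with a neutral titanium methylidene, so the gamma stereocentre C1 (the less stable epimer) cannot equilibrate through a dienolate and no new stereocentre is formed.

Step 7
Reactants: 10 diene; 11 benzaldehyde; 12 2,4,6-trihydroxybenzene-1,3-dicarbaldehyde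
Product: 14 guajadial D, via ortho-quinone methide 13 (not isolated)
Conditions: MeNHCH2CH2NHMe (20 mol %), AcOH (20 mol %), (CF3)2CHOH, 50 °C
Reagents that add atoms: none
Why: Knoevenagel condensation gives the ortho-quinone methide, which undergoes an inverse-electron-demand oxa-Diels–Alder reaction across the electron-rich exocyclic C4=C15 bond with oxygen going to the more substituted C4, from the alpha face (axial C–O bond formation on the ring A half-chair, away from the pseudo-axial isopropyl on C7) and with the bicyclic part exo so that phenyl ends trans to C5, which gives the (4S,1'S) configuration by substrate control.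

**Compound list**

1 | (1R,5S)-6,6-dimethylbicyclo[3.1.1]heptan-2-one, (+)-nopinone | O=C1CC[C@H]2C[C@@H]1C2(C)C | starting material
2 | (1R,5R)-6,6-dimethylbicyclo[3.1.1]hept-3-en-2-one, (+)-apoverbenone | O=C1C=C[C@H]2C[C@@H]1C2(C)C | intermediate
3 | 2-(tert-butyldimethylsilyloxy)buta-1,3-diene | C=CC(=C)O[Si](C)(C)C(C)(C)C | starting material
4 | (1R,2S,7S,9R)-4-(tert-butyldimethylsilyloxy)-10,10-dimethyltricyclo[7.1.1.0(2,7)]undec-4-en-8-one; ring A cis-fused, both ring-fusion hydrogens syn to the gem-dimethyl bridge | O=C1[C@H]2CC=C(O[Si](C)(C)C(C)(C)C)C[C@H]2[C@H]3C[C@@H]1C3(C)C | intermediate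
5 | (1R,2S,7S,9R)-4-(tert-butyldimethylsilyloxy)-10,10-dimethyl-8-methylidenetricyclo[7.1.1.0(2,7)]undec-4-ene | C=C1[C@H]2CC=C(O[Si](C)(C)C(C)(C)C)C[C@H]2[C@H]3C[C@@H]1C3(C)C | intermediate
6 | (1R,2S,7S,9R)-10,10-dimethyl-8-methylidenetricyclo[7.1.1.0(2,7)]undecan-4-one | C=C1[C@H]2CCC(=O)C[C@H]2[C@H]3C[C@@H]1C3(C)C | intermediate
7 | (4aR,5R,8S,8aS)-5-methyl-8-(propan-2-yl)octahydronaphthalen-2(1H)-one; cis-fused, methyl cis to C2, isopropyl trans to C2 and C5 | CC(C)[C@@H]1CC[C@@H](C)[C@H]2CCC(=O)C[C@@H]12 | intermediate
8 | trimethyl{[(4aR,5R,8S,8aS)-5-methyl-8-(propan-2-yl)-3,4,4a,5,6,7,8,8a-octahydronaphthalen-2-yl]oxy}silane | CC(C)[C@@H]1CC[C@@H](C)[C@H]2CCC(O[Si](C)(C)C)=C[C@@H]12 | intermediate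
9 | (4aR,5R,8S)-5-methyl-8-(propan-2-yl)-4,4a,5,6,7,8-hexahydronaphthalen-2(3H)-one | CC(C)[C@@H]1CC[C@@H](C)[C@H]2CCC(=O)C=C12 | intermediate
10 | (1S,4R,4aR)-4-methyl-7-methylidene-1-(propan-2-yl)-1,2,3,4,4a,5,6,7-octahydronaphthalene | CC(C)[C@@H]1CC[C@@H](C)[C@H]2CCC(=C)C=C12 | intermediate
11 | benzaldehyde | O=Cc1ccccc1 | starting material
12 | 2,4,6-trihydroxybenzene-1,3-dicarbaldehyde | O=Cc1c(O)c(C=O)c(O)cc1O | starting material
13 | (E)-5-benzylidene-2,4-dihydroxy-6-oxocyclohexa-1,3-diene-1,3-dicarbaldehyde | O=CC1=C(O)C(C=O)=C(O)/C(=C\c2ccccc2)C1=O | intermediate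
14 | guajadial D | CC(C)[C@@H]1CC[C@@H](C)[C@H]2CC[C@@]3(C=C12)C[C@@H](c1ccccc1)c1c(O)c(C=O)c(O)c(C=O)c1O3 | target

**Totals and risks**

Total step count: 7. Longest linear sequence: 7 steps (1 to 14).

The three steps most likely to fail are steps 2, 4 and 7.

Step 2 may be too slow, because cyclic enones are modest dienophiles and the silyloxydiene can decompose at 150 °C. The fallback sets out from 2 and uses the far more reactive trans-1-methoxy-3-(trimethylsilyloxy)buta-1,3-diene (PhMe, 80 °C), which adds on the same face to give the methoxy silyl enol ether cycloadduct F1. Dilute HCl in THF converts this into the tricyclic enedione F2. Rhodium-catalysed 1,4-hydrosilylation of its enone (t-BuMe2SiH, RhCl(PPh3)3 cat., PhH, 50 °C) then gives the silyl enol ether 4, where the route is rejoined.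

Step 4 may stop at the ring-opened alkene, reduce the radical before the cyclobutane fragments, or touch the ketone. The fallback sets out from 4 and opens the cyclobutane at the ketone stage by ketyl fragmentation (SmI2, t-BuOH, THF/HMPA, 0 °C) to give the ring-opened keto silyl enol ether F3. Neutral methylenation (Cp2TiMe2, PhMe, 65 °C) gives the methylidene silyl enol ether F4. Hydrogenation of only the exocyclic alkene from the face away from the axial C1–C2 bond (H2, RhCl(PPh3)3, PhH) gives the saturated silyl enol ether F5, and aqueous HCl in THF hydrolyses it to 7, where the route is rejoined.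

Step 7 may give a low yield or a mixture of C4/C1' diastereomers, and the strained diene may isomerise under acid. The fallback sets out from 10 and runs the same three-component reaction with phloroglucinol and benzaldehyde; the 6-benzylidene-3,5-dihydroxycyclohexa-2,4-dien-1-one F6 formed in the flask is trapped by 10 to give the bis-deformyl chroman F7. Two-fold ortho-formylation of its free phenol ring (MgCl2, Et3N, paraformaldehyde, MeCN, reflux) then gives 14.

Step 5 also carries a regiochemical risk (enolisation toward C3 instead of C5) that must be checked on the first run.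

**Further compounds**

F1 | step 2 | methoxy silyl enol ether cycloadduct of 2 (methoxy epimers at C2) | O=C1[C@H]2C(OC)C=C(O[Si](C)(C)C)C[C@H]2[C@H]3C[C@@H]1C3(C)C
F2 | step 2 | tricyclic enedione, 10,10-dimethyltricyclo[7.1.1.0(2,7)]undec-5-ene-4,8-dione | O=C1[C@H]2C=CC(=O)C[C@H]2[C@H]3C[C@@H]1C3(C)C
F3 | step 4 | ring-opened keto silyl enol ether (cis-fused, isopropyl on C7, ketone on C10) | CC(C)[C@@H]1CCC(=O)[C@H]2CC=C(O[Si](C)(C)C(C)(C)C)C[C@@H]12
F4 | step 4 | methylidene silyl enol ether (C10 methylidene) | CC(C)[C@@H]1CCC(=C)[C@H]2CC=C(O[Si](C)(C)C(C)(C)C)C[C@@H]12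
F5 | step 4 | saturated silyl enol ether (C10 methyl equatorial) | CC(C)[C@@H]1CC[C@@H](C)[C@H]2CC=C(O[Si](C)(C)C(C)(C)C)C[C@@H]12
F6 | step 7 | 6-benzylidene-3,5-dihydroxycyclohexa-2,4-dien-1-one | O=C1C=C(O)C=C(O)/C1=C\c1ccccc1
F7 | step 7 | bis-deformyl chroman (guajadial D lacking both formyl groups) | CC(C)[C@@H]1CC[C@@H](C)[C@H]2CC[C@@]3(C=C12)C[C@@H](c1ccccc1)c1c(O)cc(O)cc1O3
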